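Numbering the chain from the ester carbon (C1) to the brominated terminus (C20), everything rests on unzipping a cyclopentene. The oxolane (O, C5–C8) has bare ring carbons C6 and C7 and a four-carbon arm (C4–C1) on C5: the footprint of a cyclopent-2-enyl ether opened at its alkene, with its carbinol carbon C5 tied through C6 to a vinyl carbon C7 on C8. One ring-rearrangement metathesis thus closes the dihydrofuran (C6=C7), opens the carbocycle and releases the arm as a butenyl chain (C2=C1), both stereocentres passing through untouched. The precursor is the (1R)-cyclopent-2-enyl ether of a (3S) vinyl(silylethynyl)carbinol, made by iridium-catalysed allylic etherification; ester formation, ring saturation and a Sonogashira coupling finish.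

Key step: step 7

Remark: the (Sa,Sc,Sc) phosphoramidite in step 6 is assigned by analogy with aryl-substituted (E)-allylic carbonates, which share the substituent priority pattern of the alkynyl case; if a first run gave the (3R) ether, the mirror-image ligand would be used with nothing else changed.

Step 1
Reactants: 1 2-bromocyclopent-2-en-1-one
Product: 2 (1R)-2-bromocyclopent-2-en-1-ol
Conditions: (S)-2-methyl-CBS-oxazaborolidine (10 mol%), BH3·SMe2, THF, 0 °C; MeOH
Reagents that add atoms: none
Why: Corey–Bakshi–Shibata reduction, in which the ketone binds the oxazaborolidine boron anti to the larger bromovinyl flank and borane delivers hydride to one face, which should set C1 as R.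

Step 2
Reactants: 2 (1R)-2-bromocyclopent-2-en-1-ol
Product: 4 (1R)-cyclopent-2-en-1-ol, via dilithio alkoxide 3 (not isolated)
Conditions: t-BuLi (3.2 equiv), Et2O, −78 °C; H2O, −78 °C → rt
Reagents that add atoms: tert-butyllithium, [Li]C(C)(C)C (its lithium is held only in 3)
Why: Bromine–lithium exchange on the lithium alkoxide followed by protonation removes the halogen without touching the carbinol carbon, so the R configuration should be carried over unchanged.

Step 3
Reactants: 5 3-[tri(propan-2-yl)silyl]prop-2-ynal; 6 triethyl phosphonoacetate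
Product: 7 ethyl (2E)-5-[tri(propan-2-yl)silyl]pent-2-en-4-ynoate
Conditions: NaH, THF, 0 °C; then 5, −78 → 0 °C
Reagents that add atoms: none
Why: Horner–Wadsworth–Emmons olefination with a stabilised phosphonate anion should give the (E)-enynoate, the low temperature protecting the ynal from conjugate addition.

Step 4
Reactants: 7 ethyl (2E)-5-[tri(propan-2-yl)silyl]pent-2-en-4-ynoate
Product: 8 (2E)-5-[tri(propan-2-yl)silyl]pent-2-en-4-yn-1-ol
Conditions: i-Bu2AlH (2.2 equiv), CH2Cl2, −78 °C; aq potassium sodium tartrate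
Reagents that add atoms: none
Why: 1,2-Reduction of the conjugated ester by i-Bu2AlH at low temperature should stop at the allylic alcohol and leave the enyne and the silyl cap intact.

Step 5
Reactants: 8 (2E)-5-[tri(propan-2-yl)silyl]pent-2-en-4-yn-1-ol
Product: 9 tert-butyl (2E)-5-[tri(propan-2-yl)silyl]pent-2-en-4-yn-1-yl carbonate
Conditions: Boc2O, n-Bu4NHSO4 (cat.), 30% aq NaOH, CH2Cl2, 0 °C → rt
Reagents that add atoms: di-tert-butyl dicarbonate, CC(C)(C)OC(=O)OC(=O)OC(C)(C)C
Why: Phase-transfer O-acylation gives the tert-butyl carbonate, chosen as leaving group because the tert-butoxide it releases does not compete with the alkoxide nucleophile of the next step.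

Step 6
Reactants: 4 (1R)-cyclopent-2-en-1-ol; 9 tert-butyl (2E)-5-[tri(propan-2-yl)silyl]pent-2-en-4-yn-1-yl carbonate
Product: 12 tri(propan-2-yl){(3S)-3-[(1R)-cyclopent-2-en-1-yloxy]pent-4-en-1-yn-1-yl}silane, via lithium (1R)-cyclopent-2-en-1-olate 10 (not isolated), via [(1R)-cyclopent-2-en-1-yloxy]copper 11 (not isolated)
Conditions: 4 (2 equiv), n-BuLi, THF, 0 °C; CuI, rt; then 9, [Ir(cod)Cl]2 (2 mol%), (Sa,Sc,Sc)-(1,1′-binaphthalene-2,2′-diyl) N,N-bis(1-phenylethyl)phosphoramidite (4 mol%), THF, rt; aq NH4Cl
Reagents that add atoms: n-butyllithium, [Li]CCCC (its lithium is held only in 10); copper iodide CuI, [Cu]I (its copper is held only in 11)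
Why: Iridium-catalysed asymmetric allylic etherification with a monovalent copper alkoxide, in which the allyliridium complex formed by loss of the carbonate is attacked at its alkynyl-substituted terminus to give the branched ether, the chiral phosphoramidite complex setting the new C3 centre as S while the (1R) centre of the alkoxide is carried in unchanged.

Step 7
Reactants: 12 tri(propan-2-yl){(3S)-3-[(1R)-cyclopent-2-en-1-yloxy]pent-4-en-1-yn-1-yl}silane
Product: 13 tri(propan-2-yl){[(2S,5R)-5-(but-3-en-1-yl)-2,5-dihydrofuran-2-yl]ethynyl}silane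
Conditions: second-generation Grubbs catalyst RuCl2(H2IMes)(PCy3)(=CHPh) (5 mol%), ethylene (1 atm), CH2Cl2 (0.01 M), rt → 40 °C
Reagents that add atoms: ethene, C=C
Why: The ruthenium methylidene should exchange with the unhindered vinyl group to place the alkylidene on C7, which adds across the cyclopentene double bond in an intramolecular [2+2] step; cycloreversion of the ruthenacyclobutane forms C6=C7 and shifts the carbene to C2, where ethylene caps it as the C2=C1 methylene and returns the methylidene. The closest known reaction type is the ring-rearrangement metathesis (ring-opening and ring-closing in tandem) of cycloalkenyl allyl ethers and amines to dihydrofurans and dihydropyrroles. The one new ring, the 2,5-dihydrofuran (O, C5, C6, C7, C8), closes by ring-closing olefin metathesis through a fused ruthenacyclobutane, its double bond ending inside the ring as the carbocycle opens. No stereocentre is created: only sp2 carbons change partners, so the (1R) and (3S) centres of 12 become C5 (R) and C8 (S) of a trans-2,5-disubstituted ring. The step needs chemoselectivity for the two alkenes over the alkyne, secured by the bulky triisopropylsilyl cap, and suppression of oligomers, secured by dilution and ethylene. The equilibrium should favour 13 because the dihydrofuran lacks the eclipsed CH2–CH2 pair that strains the cyclopentene.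

Step 8
Reactants: 13 tri(propan-2-yl){[(2S,5R)-5-(but-3-en-1-yl)-2,5-dihydrofuran-2-yl]ethynyl}silane
Product: 15 4-[(2R,5S)-5-{[tri(propan-2-yl)silyl]ethynyl}-2,5-dihydrofuran-2-yl]butan-1-ol, via B-alkyl-9-borabicyclononane 14 (not isolated)
Conditions: 9-BBN (1.3 equiv), THF, 0 °C → rt; then aq NaOH, 30% H2O2, 0 °C → rt
Reagents that add atoms: 9-borabicyclo[3.3.1]nonane, C1CC2CCCC(C1)B2 (its boron bicycle is held only in 14); hydrogen peroxide, OO
Why: Brown hydroboration–oxidation with bulky 9-BBN is anti-Markovnikov and should select the monosubstituted terminal alkene over the cis-disubstituted ring alkene and the shielded silyl alkyne, alkaline peroxide then replacing boron by hydroxyl at C1.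

Step 9
Reactants: 15 4-[(2R,5S)-5-{[tri(propan-2-yl)silyl]ethynyl}-2,5-dihydrofuran-2-yl]butan-1-ol
Product: 16 4-[(2R,5S)-5-{[tri(propan-2-yl)silyl]ethynyl}oxolan-2-yl]butan-1-ol
Conditions: TsNHNH2 (excess, in portions), NaOAc, DME/H2O, reflux
Reagents that add atoms: none
Why: Diimide reduction, in which diazene transfers two hydrogens in a concerted syn step to the unhindered cis ring alkene, should leave the internal alkyne behind its bulky silyl group and does not involve C5 or C8.

Step 10
Reactants: 16 4-[(2R,5S)-5-{[tri(propan-2-yl)silyl]ethynyl}oxolan-2-yl]butan-1-ol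
Product: 18 4-[(2R,5S)-5-{[tri(propan-2-yl)silyl]ethynyl}oxolan-2-yl]butanoic acid, via oxolanyl butanal 17 (not isolated)
Conditions: TEMPO (20 mol%), PhI(OAc)2 (2.5 equiv), MeCN/H2O (1:1), rt
Reagents that add atoms: water, O
Why: Oxoammonium (TEMPO) oxidation with PhI(OAc)2 as terminal oxidant should take the primary alcohol to the aldehyde and, through its hydrate in aqueous acetonitrile, on to the acid without touching the saturated ether ring or the silyl alkyne.

Step 11
Reactants: 18 4-[(2R,5S)-5-{[tri(propan-2-yl)silyl]ethynyl}oxolan-2-yl]butanoic acid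
Product: 19 methyl 4-[(2R,5S)-5-{[tri(propan-2-yl)silyl]ethynyl}oxolan-2-yl]butanoate
Conditions: MeI, K2CO3, DMF, rt
Reagents that add atoms: iodomethane, CI
Why: SN2 O-alkylation of the potassium carboxylate by iodomethane gives the methyl ester under conditions to which the silyl alkyne and both stereocentres are inert.

Step 12
Reactants: 19 methyl 4-[(2R,5S)-5-{[tri(propan-2-yl)silyl]ethynyl}oxolan-2-yl]butanoate
Product: 20 methyl 4-[(2R,5S)-5-ethynyloxolan-2-yl]butanoate
Conditions: TBAF (1.1 equiv), THF, 0 °C
Reagents that add atoms: none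
Why: Fluoride-induced protodesilylation cleaves the C(sp)–Si bond, and brief exposure at 0 °C should spare the methyl ester and the propargylic ether centre.

Step 13
Reactants: 21 hept-6-yn-1-ol
Product: 23 (6E)-7-iodohept-6-en-1-ol, via O-zirconated alkenylzirconocene chloride 22 (not isolated)
Conditions: Cp2Zr(H)Cl (2.3 equiv), THF, rt, dark; then I2, 0 °C
Reagents that add atoms: zirconocene chloride hydride Cp2Zr(H)Cl, Cl[ZrH](C1C=CC=C1)C1C=CC=C1 (its zirconium is held only in 22); iodine, II
Why: Hydrozirconation–iodination, in which one equivalent of the hydride is consumed by the hydroxyl group, the second adds syn with zirconium on the terminal carbon, and iodine cleaves the C–Zr bond with retention to give the (E)-iodoalkene.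

Step 14
Reactants: 23 (6E)-7-iodohept-6-en-1-ol
Product: 24 (6E)-7-iodohept-6-enal
Conditions: TEMPO (10 mol%), PhI(OAc)2 (1.1 equiv), CH2Cl2, rt
Reagents that add atoms: none
Why: TEMPO-catalysed oxidation in anhydrous dichloromethane should stop at the aldehyde and tolerate the iodoalkene.

Step 15
Reactants: 24 (6E)-7-iodohept-6-enal; 25 (triphenylphosphoranylidene)acetaldehyde
Product: 26 (2E,8E)-9-iodonona-2,8-dienal
Conditions: toluene, 80 °C
Reagents that add atoms: none
Why: Wittig olefination with the stabilised formylmethylene ylide extends the aldehyde by two carbons to the (E)-enal, the less electrophilic conjugated product resisting a second homologation.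

Step 16
Reactants: 26 (2E,8E)-9-iodonona-2,8-dienal
Product: 27 (1E,3E,9E)-1-bromo-10-iododeca-1,3,9-triene
Conditions: CrCl2 (6 equiv), CHBr3 (2 equiv), THF, 0 °C → rt, dark
Reagents that add atoms: bromoform, BrC(Br)Br
Why: Takai olefination, in which the geminal dichromium species from bromoform adds to the enal and eliminates to the (E)-bromoalkene, should give mainly the (1E,3E)-bromodiene and leave the iodoalkene alone in the absence of nickel.

Step 17
Reactants: 20 methyl 4-[(2R,5S)-5-ethynyloxolan-2-yl]butanoate; 27 (1E,3E,9E)-1-bromo-10-iododeca-1,3,9-triene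
Product: 28 methyl 4-[(2R,5S)-5-[(3E,9E,11E)-12-bromododeca-3,9,11-trien-1-yn-1-yl]oxolan-2-yl]butanoate
Conditions: Pd(PPh3)4 (5 mol%), CuI (10 mol%), Et3N, THF (degassed), 27 in slight excess, 0 °C → rt, dark
Reagents that add atoms: none
Why: Sonogashira coupling, in which zerovalent palladium inserts into the C–I bond far faster than into the C–Br bond of the bromodiene at or below room temperature, so the copper acetylide of 20 should couple only at C11 with retention of the (E) geometry.

Compound list
1 | 2-bromocyclopent-2-en-1-one | O=C1CCC=C1Br | starting material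
2 | (1R)-2-bromocyclopent-2-en-1-ol | O[C@@H]1CCC=C1Br | intermediate
3 | lithium (1R)-2-lithiocyclopent-2-en-1-olate | [Li]O[C@@H]1CCC=C1[Li] | intermediate (not isolated)
4 | (1R)-cyclopent-2-en-1-ol | O[C@@H]1CCC=C1 | intermediate
5 | 3-[tri(propan-2-yl)silyl]prop-2-ynal | O=CC#C[Si](C(C)C)(C(C)C)C(C)C | starting material
6 | triethyl phosphonoacetate | CCOC(=O)CP(=O)(OCC)OCC | starting material
7 | ethyl (2E)-5-[tri(propan-2-yl)silyl]pent-2-en-4-ynoate | CCOC(=O)/C=C/C#C[Si](C(C)C)(C(C)C)C(C)C | intermediate
8 | (2E)-5-[tri(propan-2-yl)silyl]pent-2-en-4-yn-1-ol | OC/C=C/C#C[Si](C(C)C)(C(C)C)C(C)C | intermediate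
9 | tert-butyl (2E)-5-[tri(propan-2-yl)silyl]pent-2-en-4-yn-1-yl carbonate | CC(C)(C)OC(=O)OC/C=C/C#C[Si](C(C)C)(C(C)C)C(C)C | intermediate
10 | lithium (1R)-cyclopent-2-en-1-olate | [Li]O[C@@H]1CCC=C1 | intermediate (not isolated)
11 | [(1R)-cyclopent-2-en-1-yloxy]copper | [Cu]O[C@@H]1CCC=C1 | intermediate (not isolated)
12 | tri(propan-2-yl){(3S)-3-[(1R)-cyclopent-2-en-1-yloxy]pent-4-en-1-yn-1-yl}silane | C=C[C@H](O[C@@H]1CCC=C1)C#C[Si](C(C)C)(C(C)C)C(C)C | intermediate
13 | tri(propan-2-yl){[(2S,5R)-5-(but-3-en-1-yl)-2,5-dihydrofuran-2-yl]ethynyl}silane | C=CCC[C@@H]1C=C[C@@H](C#C[Si](C(C)C)(C(C)C)C(C)C)O1 | intermediate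
14 | 9-{4-[(2R,5S)-5-{[tri(propan-2-yl)silyl]ethynyl}-2,5-dihydrofuran-2-yl]butyl}-9-borabicyclo[3.3.1]nonane | C1CC2CCCC(C1)B2CCCC[C@@H]1C=C[C@@H](C#C[Si](C(C)C)(C(C)C)C(C)C)O1 | intermediate (not isolated)
15 | 4-[(2R,5S)-5-{[tri(propan-2-yl)silyl]ethynyl}-2,5-dihydrofuran-2-yl]butan-1-ol | OCCCC[C@@H]1C=C[C@@H](C#C[Si](C(C)C)(C(C)C)C(C)C)O1 | intermediate
16 | 4-[(2R,5S)-5-{[tri(propan-2-yl)silyl]ethynyl}oxolan-2-yl]butan-1-ol | OCCCC[C@@H]1CC[C@@H](C#C[Si](C(C)C)(C(C)C)C(C)C)O1 | intermediate
17 | 4-[(2R,5S)-5-{[tri(propan-2-yl)silyl]ethynyl}oxolan-2-yl]butanal | O=CCCC[C@@H]1CC[C@@H](C#C[Si](C(C)C)(C(C)C)C(C)C)O1 | intermediate (not isolated)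
18 | 4-[(2R,5S)-5-{[tri(propan-2-yl)silyl]ethynyl}oxolan-2-yl]butanoic acid | OC(=O)CCC[C@@H]1CC[C@@H](C#C[Si](C(C)C)(C(C)C)C(C)C)O1 | intermediate
19 | methyl 4-[(2R,5S)-5-{[tri(propan-2-yl)silyl]ethynyl}oxolan-2-yl]butanoate | COC(=O)CCC[C@@H]1CC[C@@H](C#C[Si](C(C)C)(C(C)C)C(C)C)O1 | intermediate
20 | methyl 4-[(2R,5S)-5-ethynyloxolan-2-yl]butanoate | COC(=O)CCC[C@@H]1CC[C@@H](C#C)O1 | intermediate
21 | hept-6-yn-1-ol | C#CCCCCCO | starting material
22 | chlorobis(cyclopentadienyl)[(1E)-7-{[chlorobis(cyclopentadienyl)zirconio]oxy}hept-1-en-1-yl]zirconium | Cl[Zr](OCCCCC/C=C/[Zr](Cl)(C1C=CC=C1)C1C=CC=C1)(C1C=CC=C1)C1C=CC=C1 | intermediate (not isolated)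
23 | (6E)-7-iodohept-6-en-1-ol | OCCCCC/C=C/I | intermediate
24 | (6E)-7-iodohept-6-enal | O=CCCCC/C=C/I | intermediate
25 | (triphenylphosphoranylidene)acetaldehyde | O=CC=P(c1ccccc1)(c1ccccc1)c1ccccc1 | starting material
26 | (2E,8E)-9-iodonona-2,8-dienal | O=C/C=C/CCCC/C=C/I | intermediate
27 | (1E,3E,9E)-1-bromo-10-iododeca-1,3,9-triene | Br/C=C/C=C/CCCC/C=C/I | intermediate
28 | methyl 4-[(2R,5S)-5-[(3E,9E,11E)-12-bromododeca-3,9,11-trien-1-yn-1-yl]oxolan-2-yl]butanoate | COC(=O)CCC[C@@H]1CC[C@@H](C#C/C=C/CCCC/C=C/C=C/Br)O1 | target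

Total step count: 17. Longest linear sequence: 11 steps (steps 3, 4, 5, 6, 7, 8, 9, 10, 11, 12 and 17).

Steps most likely to fail

Step 7. The relay may stall through reversion to the carbocycle, oligomerisation at the new terminal alkene, or migration of the ring double bond by ruthenium hydrides. The fallback closes the dihydrofuran by a plain ring-closing metathesis of a bis-allylic ether that has no cycloalkene to open and already carries the arm as a protected butanol. It sets out from 9. Vinylmagnesium bromide would be added to purchased 5-{[tert-butyl(dimethyl)silyl]oxy}pentanal to give racemic 7-{[tert-butyl(dimethyl)silyl]oxy}hept-1-en-3-ol F1. A Sharpless kinetic resolution (Ti(OiPr)4, L-(+)-diisopropyl tartrate, t-BuOOH) should leave (3R)-7-{[tert-butyl(dimethyl)silyl]oxy}hept-1-en-3-ol F2. As in step 6, n-BuLi would give the lithium alkoxide F3 and CuI the copper alkoxide F4, which would be joined with 9 under the same iridium catalyst to give the diallyl ether tert-butyl(dimethyl){[(5R)-5-({(3S)-5-[tri(propan-2-yl)silyl]pent-1-en-4-yn-3-yl}oxy)hept-6-en-1-yl]oxy}silane F5. The second-generation Grubbs catalyst should close F5 to tert-butyl(dimethyl)(4-{(2R,5S)-5-{[tri(propan-2-yl)silyl]ethynyl}-2,5-dihydrofuran-2-yl}butoxy)silane F6, and pyridinium p-toluenesulfonate in methanol would remove the silyl ether without touching the silyl alkyne. The route is rejoined at 15.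

Step 6. The hindered secondary copper alkoxide may react slowly, give linear ether, or give poor diastereocontrol. The fallback makes the two carbon–oxygen bonds in the opposite order and sets out from 9. Iridium-catalysed allylic hydroxylation with KHCO3 as oxygen nucleophile, under the same [Ir(cod)Cl]2–phosphoramidite catalyst, should give (3S)-5-[tri(propan-2-yl)silyl]pent-1-en-4-yn-3-ol F7. Et2Zn would convert it into the zinc bis-alkoxide F8, which would be allylated with racemic tert-butyl cyclopent-2-en-1-yl carbonate F9 (from purchased racemic cyclopent-2-en-1-ol and Boc2O) under Pd2(dba)3 and the DACH-phenyl Trost ligand. The ligand antipode would be chosen so that attack on the symmetric cyclopentenyl–palladium intermediate gives the (1R) ether carbon. The route is rejoined at 12.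

Step 16. The olefination may give an inseparable share of the (1Z) isomer, and bromine may be exchanged for chlorine from the chromium salt. The fallback builds the bromodiene stereospecifically from an alkyne and sets out from 26. The Ohira–Bestmann reagent (dimethyl (1-diazo-2-oxopropyl)phosphonate, K2CO3, MeOH) should give (3E,9E)-10-iododeca-3,9-dien-1-yne F10. Hydrozirconation with Cp2Zr(H)Cl would give the dienylzirconocene chloride F11, and N-bromosuccinimide cleaves its C–Zr bond with retention. The route is rejoined at 27.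

Further compounds
F1 | step 7 | 7-{[tert-butyl(dimethyl)silyl]oxy}hept-1-en-3-ol (racemic) | C=CC(O)CCCCO[Si](C)(C)C(C)(C)C
F2 | step 7 | (3R)-7-{[tert-butyl(dimethyl)silyl]oxy}hept-1-en-3-ol | C=C[C@H](O)CCCCO[Si](C)(C)C(C)(C)C
F3 | step 7 | lithium (3R)-7-{[tert-butyl(dimethyl)silyl]oxy}hept-1-en-3-olate | [Li]O[C@@H](C=C)CCCCO[Si](C)(C)C(C)(C)C
F4 | step 7 | {[(3R)-7-{[tert-butyl(dimethyl)silyl]oxy}hept-1-en-3-yl]oxy}copper | [Cu]O[C@@H](C=C)CCCCO[Si](C)(C)C(C)(C)C
F5 | step 7 | tert-butyl(dimethyl){[(5R)-5-({(3S)-5-[tri(propan-2-yl)silyl]pent-1-en-4-yn-3-yl}oxy)hept-6-en-1-yl]oxy}silane | C=C[C@@H](CCCCO[Si](C)(C)C(C)(C)C)O[C@@H](C=C)C#C[Si](C(C)C)(C(C)C)C(C)C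
F6 | step 7 | tert-butyl(dimethyl)(4-{(2R,5S)-5-{[tri(propan-2-yl)silyl]ethynyl}-2,5-dihydrofuran-2-yl}butoxy)silane | CC(C)(C)[Si](C)(C)OCCCC[C@@H]1C=C[C@@H](C#C[Si](C(C)C)(C(C)C)C(C)C)O1
F7 | step 6 | (3S)-5-[tri(propan-2-yl)silyl]pent-1-en-4-yn-3-ol | C=C[C@H](O)C#C[Si](C(C)C)(C(C)C)C(C)C
F8 | step 6 | zinc bis{(3S)-5-[tri(propan-2-yl)silyl]pent-1-en-4-yn-3-olate} | C=C[C@H](O[Zn]O[C@@H](C=C)C#C[Si](C(C)C)(C(C)C)C(C)C)C#C[Si](C(C)C)(C(C)C)C(C)C
F9 | step 6 | tert-butyl cyclopent-2-en-1-yl carbonate (racemic) | CC(C)(C)OC(=O)OC1CCC=C1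
F10 | step 16 | (3E,9E)-10-iododeca-3,9-dien-1-yne | C#C/C=C/CCCC/C=C/I
F11 | step 16 | chlorobis(cyclopentadienyl)[(1E,3E,9E)-10-iododeca-1,3,9-trien-1-yl]zirconium | Cl[Zr](/C=C/C=C/CCCC/C=C/I)(C1C=CC=C1)C1C=CC=C1
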